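Numbering: ring A = C1 (CMe2), C2 (CHBr), C3, C4 (CHOH), C5 (CMe); ring B = C6 (COH), C7, C8, C9 (CMe), C14 (COH), C15; ring C = C9, C10 (CHBr), C11, C12, C13 (CMeOH), C14.
Enabling feature: the tertiary C6 carbinol is 1,3 and syn to the angular C14 hydroxyl across C15 of ring B, so a C6 ketone lying β to C14–OH can take up a C7 carbanion inside a samarium chelate that already holds the diol geometry.
Retrosynthesis: C4–O–Si (last), then C6–C7 (ring B), then C7–I and both C–Br bonds back to carbinols, then C14–C15 between a ring A allylsilane and a ring C ketone.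
Forward: ring A (from 2,2-dimethylcyclopentane-1,3-dione) and ring C (from 2-methylcyclohexane-1,3-dione and allyl bromide) are made separately, joined at C14–C15, brominated twice in one operation, and ring B is closed last.
Stereochemistry: C2 and C9/C10 from oxazaborolidine desymmetrisations; C4/C5 from an epoxidation anti to C2–O and a stereospecific methyl shift; C13 and C14 from face-selective enolate hydroxylation and chelation-controlled allylation; both bromides by SN2 inversion; C6 from the chelate.

Key step: step 22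

Assumption: in both oxazaborolidine reductions the fully substituted α-carbon is taken to act as the large group, so the (R)-catalyst should give (S)-2 and the (S)-catalyst (2R,3R)-18; if the sense proved opposite, the antipodal catalyst would be used.

Step 1
Reactants: 1 2,2-dimethylcyclopentane-1,3-dione
Product: 2 (S)-3-hydroxy-2,2-dimethylcyclopentan-1-one
Conditions: (R)-Me-CBS oxazaborolidine [(R)-1-methyl-3,3-diphenyltetrahydro-1H,3H-pyrrolo[1,2-c][1,3,2]oxazaborole] (10 mol %), catecholborane, toluene, −78 °C
Reagents that add atoms: none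
Why: Corey–Bakshi–Shibata reduction desymmetrises the prochiral dione, the catalyst choosing the carbonyl face so that the future C2 carbinol is formed as the S alcohol.

Step 2
Reactants: 2 (S)-3-hydroxy-2,2-dimethylcyclopentan-1-one
Product: 3 (S)-2,2-dimethyl-3-(triethylsilyloxy)cyclopentan-1-one
Conditions: Et3SiCl, imidazole, DMF, 0 °C → rt
Reagents that add atoms: chlorotriethylsilane, CC[Si](Cl)(CC)CC
Why: Silylation with a silyl chloride and imidazole is mild enough to avoid retro-aldol opening of the β-hydroxy ketone, and the silyl ether later shields one face of ring A.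

Step 3
Reactants: 3 (S)-2,2-dimethyl-3-(triethylsilyloxy)cyclopentan-1-one
Product: 5 (S)-5,5-dimethyl-4-(triethylsilyloxy)cyclopent-1-en-1-yl trifluoromethanesulfonate, via potassium enolate 4 (not isolated)
Conditions: KN(SiMe3)2, THF, −78 °C; PhNTf2, −78 → 0 °C
Reagents that add atoms: N-phenylbis(trifluoromethanesulfonimide), FC(F)(F)S(=O)(=O)N(c1ccccc1)S(=O)(=O)C(F)(F)F
Why: Enolate O-triflation; only C4 carries α-hydrogens (C1 is quaternary), so a single enol triflate can form.

Step 4
Reactants: 5 enol triflate
Product: 6 methyl (S)-5,5-dimethyl-4-(triethylsilyloxy)cyclopent-1-ene-1-carboxylate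
Conditions: Pd(OAc)2 (5 mol %), PPh3, CO (1 atm), MeOH, Et3N, DMF, 50 °C
Reagents that add atoms: carbon monoxide, [C-]#[O+]; methanol, CO
Why: Palladium-catalysed alkoxycarbonylation of an enol triflate (oxidative addition, CO insertion, methanolysis) installs C6 at the ester oxidation level next to the quaternary C1.

Step 5
Reactants: 6 unsaturated methyl ester
Product: 8 2-[(S)-5,5-dimethyl-4-(triethylsilyloxy)cyclopent-1-en-1-yl]propan-2-ol, via methyl ketone 7 (not isolated)
Conditions: MeLi (3 equiv), Et2O, −78 → 0 °C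
Reagents that add atoms: methyllithium, [Li]C
Why: Double 1,2-addition of an organolithium to the unsaturated ester gives the tertiary allylic alcohol whose two methyl groups become C15 and the C5 methyl.

Step 6
Reactants: 8 tertiary allylic alcohol
Product: 9 2-[(1R,3S,5S)-2,2-dimethyl-3-(triethylsilyloxy)-6-oxabicyclo[3.1.0]hexan-1-yl]propan-2-ol
Conditions: mCPBA, NaHCO3, CH2Cl2, 0 °C
Reagents that add atoms: 3-chloroperoxybenzoic acid, OOC(=O)c1cccc(Cl)c1
Why: Prilezhaev epoxidation of the trisubstituted alkene, in which the peracid should approach the cyclopentene face opposite the C2 silyloxy group and so place the C4–C5 oxygen trans to C2–O.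

Step 7
Reactants: 9 epoxy alcohol
Product: 10 1-[(1R,3S,5S)-5-hydroxy-1,2,2-trimethyl-3-(triethylsilyloxy)cyclopentyl]ethan-1-one
Conditions: BF3·OEt2 (20 mol %), CH2Cl2, −78 → −40 °C
Reagents that add atoms: none
Why: Semipinacol rearrangement of a 2,3-epoxy alcohol, in which the Lewis acid opens the epoxide at tertiary C5 and a carbinol methyl migrates to C5 anti to the departing oxygen, forming the quaternary centre stereospecifically with the new acetyl group cis to the C4 hydroxyl.

Step 8
Reactants: 10 ring A β-hydroxy ketone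
Product: 11 1-[(1R,3S,5S)-5-(tert-butyldimethylsilyloxy)-1,2,2-trimethyl-3-(triethylsilyloxy)cyclopentyl]ethan-1-one
Conditions: t-BuMe2SiOTf, 2,6-lutidine, CH2Cl2, −78 → 0 °C
Reagents that add atoms: tert-butyldimethylsilyl trifluoromethanesulfonate, CC(C)(C)[Si](C)(C)OS(=O)(=O)C(F)(F)F
Why: Silyl triflate silylation of the hindered secondary C4 carbinol; C5 is quaternary, so the β-silyloxy ketone cannot eliminate in the base-mediated step that follows.

Step 9
Reactants: 11 ring A methyl ketone
Product: 13 1-[(1R,3S,5S)-5-(tert-butyldimethylsilyloxy)-1,2,2-trimethyl-3-(triethylsilyloxy)cyclopentyl]ethenyl trifluoromethanesulfonate, via potassium enolate 12 (not isolated)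
Conditions: KN(SiMe3)2, THF, −78 °C; PhNTf2, −78 → 0 °C
Reagents that add atoms: N-phenylbis(trifluoromethanesulfonimide), FC(F)(F)S(=O)(=O)N(c1ccccc1)S(=O)(=O)C(F)(F)F
Why: Enolate O-triflation of a methyl ketone whose other α-carbon is quaternary, so only the terminal (C6=C15) enol triflate can form.

Step 10
Reactants: 13 enol triflate
Product: 14 trimethyl{2-[(1S,3S,5S)-5-(tert-butyldimethylsilyloxy)-1,2,2-trimethyl-3-(triethylsilyloxy)cyclopentyl]prop-2-en-1-yl}silane
Conditions: Me3SiCH2MgCl, Pd(PPh3)4 (5 mol %), THF, rt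
Reagents that add atoms: (trimethylsilyl)methylmagnesium chloride, C[Si](C)(C)C[Mg]Cl
Why: Kumada cross-coupling of an enol triflate with a Grignard reagent that has no β-hydrogens gives the 2-substituted allylsilane directly.

Step 11
Reactants: 15 2-methylcyclohexane-1,3-dione; 16 allyl bromide
Product: 17 2-methyl-2-(prop-2-en-1-yl)cyclohexane-1,3-dione
Conditions: NaOH (1 M aq), rt
Reagents that add atoms: none
Why: C-Alkylation (SN2) of the stabilised dione enolate creates the prochiral quaternary carbon that becomes C9.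

Step 12
Reactants: 17 2-allyl-2-methyl dione
Product: 18 (2R,3R)-3-hydroxy-2-methyl-2-(prop-2-en-1-yl)cyclohexan-1-one
Conditions: (S)-Me-CBS oxazaborolidine [(S)-1-methyl-3,3-diphenyltetrahydro-1H,3H-pyrrolo[1,2-c][1,3,2]oxazaborole] (10 mol %), catecholborane, toluene, −78 → −40 °C
Reagents that add atoms: none
Why: Corey–Bakshi–Shibata desymmetrisation, in which the catalyst fixes the carbinol as R and hydride should add anti to the larger allyl group, so C10 and C9 are set together with the hydroxyl cis to the allyl arm (any trans isomer is removed by chromatography).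

Step 13
Reactants: 18 ring C hydroxy ketone
Product: 19 (2R,3R)-2-methyl-2-(prop-2-en-1-yl)-3-(triethylsilyloxy)cyclohexan-1-one
Conditions: Et3SiCl, imidazole, DMF, rt
Reagents that add atoms: chlorotriethylsilane, CC[Si](Cl)(CC)CC
Why: Mild silylation avoids retro-aldol cleavage and gives a bulky silyloxy group, cis to the allyl arm, that shields the lower face of ring C in the next stereo-defining steps.

Step 14
Reactants: 19 ring C silyloxy ketone
Product: 21 (2R,3R,6RS)-2,6-dimethyl-2-(prop-2-en-1-yl)-3-(triethylsilyloxy)cyclohexan-1-one, via lithium enolate 20 (not isolated)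
Conditions: LiN(i-Pr)2, THF, −78 °C; MeI, −78 → −20 °C
Reagents that add atoms: iodomethane, CI
Why: Alkylation of the only possible enolate introduces the C13 methyl, and its configuration is irrelevant because C13 is enolised again in the next step.

Step 15
Reactants: 21 2,6-dimethyl ketone
Product: 23 (2R,3R,6R)-6-hydroxy-2,6-dimethyl-2-(prop-2-en-1-yl)-3-(triethylsilyloxy)cyclohexan-1-one, via potassium enolate 22 (not isolated)
Conditions: KN(SiMe3)2, THF, −78 → −40 °C; 3-phenyl-2-(phenylsulfonyl)oxaziridine, −78 °C; AcOH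
Reagents that add atoms: 3-phenyl-2-(phenylsulfonyl)oxaziridine, O=S(=O)(N1OC1c1ccccc1)c1ccccc1
Why: Davis oxidation of the tetrasubstituted enolate, where oxygen should be delivered to the face of the C9 methyl, opposite the pseudoaxial allyl arm and the C10 silyloxy group, setting C13.

Step 16
Reactants: 23 ring C α-hydroxy ketone; 14 ring A allylsilane
Product: 24 C14–C15 coupled diol (2,10-bis-triethylsilyl, 4-tert-butyldimethylsilyl)
Conditions: TiCl4 (2 equiv), 2,6-di-tert-butyl-4-methylpyridine, CH2Cl2, −78 → −40 °C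
Reagents that add atoms: none
Why: Hosomi–Sakurai allylation in which TiCl4 turns the C13 hydroxyl into a chlorotitanium alkoxide chelated to the C14 carbonyl, holding C13–O equatorial with the allyl arm and the C13 methyl axial on the lower face (C10–OSiEt3 equatorial), so that C15 should add axially from the open face cis to the C9 methyl and set C14 with its hydroxyl trans to C13–OH.

Step 17
Reactants: 24 coupled diol
Product: 25 tetraol (C2, C10, C13, C14 hydroxyls free; C4 silyl ether kept)
Conditions: PPTS, MeOH, rt
Reagents that add atoms: none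
Why: Acid-catalysed methanolysis removes both triethylsilyl ethers, which are far more labile than the hindered secondary tert-butyldimethylsilyl ether.

Step 18
Reactants: 25 tetraol
Product: 26 C2,C10-dibromide diene diol
Conditions: CBr4, PPh3, 2,6-lutidine, toluene, 60 °C
Reagents that add atoms: tetrabromomethane, BrC(Br)(Br)Br
Why: Appel reaction in which each secondary carbinol is activated as an alkoxyphosphonium ion and displaced by bromide with inversion (SN2), turning the axial C10–O into the equatorial bromide cis to the C9 methyl and placing C2–Br cis to C4–O, while the hindered tertiary carbinols are not activated.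

Step 19
Reactants: 26 dibromide
Product: 28 keto aldehyde (C6 ketone and C7 aldehyde), via bis-ozonide 27 (not isolated)
Conditions: O3, CH2Cl2, −78 °C; PPh3, −78 °C → rt
Reagents that add atoms: ozone, [O-][O+]=O
Why: Ozonolysis with reductive work-up (Criegee mechanism) cleaves both terminal alkenes, unmasking the C6 ketone and shortening the allyl arm to the C7 aldehyde, which should sit mainly as the lactol with the C14 hydroxyl.

Step 20
Reactants: 28 keto aldehyde
Product: 29 keto triol (C7 primary alcohol)
Conditions: NaBH4, EtOH/CH2Cl2, −40 → −20 °C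
Reagents that add atoms: none
Why: Chemoselective borohydride reduction, in which the aldehyde (through its lactol) is reduced at low temperature while the C6 ketone, flanked by a quaternary carbon and a neopentylic methylene, is left.

Step 21
Reactants: 29 keto triol
Product: 30 iodo ketone (C7 primary iodide, C6 ketone β to C14–OH)
Conditions: I2, PPh3, imidazole, CH2Cl2, 0 °C; used at once
Reagents that add atoms: iodine, II
Why: Garegg–Samuelsson (Appel-type) iodination activates only the primary hydroxyl, the tertiary carbinols being too hindered to form alkoxyphosphonium ions.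

Step 22
Reactants: 30 iodo ketone
Product: 31 neoirietetraol 4-(tert-butyldimethylsilyl) ether
Conditions: SmI2 (2.5 equiv), NiI2 (2 mol %), THF, −78 → 0 °C
Reagents that add atoms: none
Why: SmI2, accelerated by catalytic NiI2, reduces the primary C7–I bond by two single-electron transfers to an alkylsamarium that adds to the C6 ketone, a samarium Barbier reaction whose closest known type is the SmI2 cyclisation of iodoalkyl ketones with 1,3-induction from a β-hydroxyl. Ring B closes by 6-exo-trig attack of C7 on the C6 carbonyl through a chair that is trans-fused to ring C, with the C9 methyl and the C14 oxygen axial. The new C6 stereocentre is controlled by the samarium ion bridging the C14 alkoxide and the C6 carbonyl oxygen, which holds the ketone oxygen axial and syn to the C14 oxygen and leaves the bulky ring A substituent equatorial. The step needs reduction of the primary iodide in preference to the two secondary neopentylic bromides and the ketone, and this is secured because alkyl iodides are reduced far faster than hindered secondary bromides by SmI2 without HMPA and a dialkyl ketone is not converted to its ketyl without a proton source. The C13 and C14 hydroxyls are tertiary and hindered, so protonation of the carbanion should be slower than ring closure.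

Step 23
Reactants: 31 neoirietetraol 4-(tert-butyldimethylsilyl) ether
Product: 32 neoirietetraol
Conditions: HF·pyridine, pyridine, THF, 0 °C → rt
Reagents that add atoms: none
Why: Fluoride-mediated desilylation under buffered, non-basic conditions frees the C4 hydroxyl without eliminating the secondary bromides or dehydrating the tertiary carbinols.

Compound list
1 | 2,2-dimethylcyclopentane-1,3-dione | CC1(C)C(=O)CCC1=O | starting material
2 | (S)-3-hydroxy-2,2-dimethylcyclopentan-1-one | CC1(C)[C@@H](O)CCC1=O | intermediate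
3 | (S)-2,2-dimethyl-3-(triethylsilyloxy)cyclopentan-1-one | CC1(C)[C@@H](O[Si](CC)(CC)CC)CCC1=O | intermediate
4 | potassium enolate of 3 (potassium (S)-5,5-dimethyl-4-(triethylsilyloxy)cyclopent-1-en-1-olate) | CC1(C)[C@@H](O[Si](CC)(CC)CC)CC=C1[O-].[K+] | intermediate (not isolated)
5 | (S)-5,5-dimethyl-4-(triethylsilyloxy)cyclopent-1-en-1-yl trifluoromethanesulfonate | CC1(C)[C@@H](O[Si](CC)(CC)CC)CC=C1OS(=O)(=O)C(F)(F)F | intermediate
6 | methyl (S)-5,5-dimethyl-4-(triethylsilyloxy)cyclopent-1-ene-1-carboxylate | CC1(C)[C@@H](O[Si](CC)(CC)CC)CC=C1C(=O)OC | intermediate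
7 | 1-[(S)-5,5-dimethyl-4-(triethylsilyloxy)cyclopent-1-en-1-yl]ethan-1-one | CC1(C)[C@@H](O[Si](CC)(CC)CC)CC=C1C(C)=O | intermediate (not isolated)
8 | 2-[(S)-5,5-dimethyl-4-(triethylsilyloxy)cyclopent-1-en-1-yl]propan-2-ol | CC1(C)[C@@H](O[Si](CC)(CC)CC)CC=C1C(C)(C)O | intermediate
9 | 2-[(1R,3S,5S)-2,2-dimethyl-3-(triethylsilyloxy)-6-oxabicyclo[3.1.0]hexan-1-yl]propan-2-ol (epoxide oxygen trans to the silyloxy group) | CC1(C)[C@@H](O[Si](CC)(CC)CC)C[C@@H]2O[C@]12C(C)(C)O | intermediate
10 | 1-[(1R,3S,5S)-5-hydroxy-1,2,2-trimethyl-3-(triethylsilyloxy)cyclopentyl]ethan-1-one (C4–OH cis to acetyl, trans to the C5 methyl and to C2–O) | CC1(C)[C@@H](O[Si](CC)(CC)CC)C[C@H](O)[C@]1(C)C(C)=O | intermediate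
11 | 1-[(1R,3S,5S)-5-(tert-butyldimethylsilyloxy)-1,2,2-trimethyl-3-(triethylsilyloxy)cyclopentyl]ethan-1-one | CC1(C)[C@@H](O[Si](CC)(CC)CC)C[C@H](O[Si](C)(C)C(C)(C)C)[C@]1(C)C(C)=O | intermediate
12 | potassium enolate of 11 (terminal C6=C15 enolate) | CC1(C)[C@@H](O[Si](CC)(CC)CC)C[C@H](O[Si](C)(C)C(C)(C)C)[C@]1(C)C(=C)[O-].[K+] | intermediate (not isolated)
13 | 1-[(1R,3S,5S)-5-(tert-butyldimethylsilyloxy)-1,2,2-trimethyl-3-(triethylsilyloxy)cyclopentyl]ethenyl trifluoromethanesulfonate | CC1(C)[C@@H](O[Si](CC)(CC)CC)C[C@H](O[Si](C)(C)C(C)(C)C)[C@]1(C)C(=C)OS(=O)(=O)C(F)(F)F | intermediate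
14 | trimethyl{2-[(1S,3S,5S)-5-(tert-butyldimethylsilyloxy)-1,2,2-trimethyl-3-(triethylsilyloxy)cyclopentyl]prop-2-en-1-yl}silane (ring A allylsilane) | CC1(C)[C@@H](O[Si](CC)(CC)CC)C[C@H](O[Si](C)(C)C(C)(C)C)[C@]1(C)C(=C)C[Si](C)(C)C | intermediate
15 | 2-methylcyclohexane-1,3-dione | CC1C(=O)CCCC1=O | starting material
16 | allyl bromide (3-bromoprop-1-ene) | C=CCBr | starting material
17 | 2-methyl-2-(prop-2-en-1-yl)cyclohexane-1,3-dione | C=CCC1(C)C(=O)CCCC1=O | intermediate
18 | (2R,3R)-3-hydroxy-2-methyl-2-(prop-2-en-1-yl)cyclohexan-1-one (OH cis to allyl) | O=C1CCC[C@@H](O)[C@@]1(C)CC=C | intermediate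
19 | (2R,3R)-2-methyl-2-(prop-2-en-1-yl)-3-(triethylsilyloxy)cyclohexan-1-one | O=C1CCC[C@@H](O[Si](CC)(CC)CC)[C@@]1(C)CC=C | intermediate
20 | lithium enolate of 19 (C13=C14 enolate) | [Li+].[O-]C1=CCC[C@@H](O[Si](CC)(CC)CC)[C@@]1(C)CC=C | intermediate (not isolated)
21 | (2R,3R,6RS)-2,6-dimethyl-2-(prop-2-en-1-yl)-3-(triethylsilyloxy)cyclohexan-1-one | O=C1C(C)CC[C@@H](O[Si](CC)(CC)CC)[C@@]1(C)CC=C | intermediate
22 | potassium enolate of 21 (tetrasubstituted C13=C14 enolate) | [K+].[O-]C1=C(C)CC[C@@H](O[Si](CC)(CC)CC)[C@@]1(C)CC=C | intermediate (not isolated)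
23 | (2R,3R,6R)-6-hydroxy-2,6-dimethyl-2-(prop-2-en-1-yl)-3-(triethylsilyloxy)cyclohexan-1-one (C13–OH cis to the C9 methyl) | O=C1[C@](C)(O)CC[C@@H](O[Si](CC)(CC)CC)[C@@]1(C)CC=C | intermediate
24 | coupled diol: ring A (C2–OSiEt3, C4–OSi-t-BuMe2 trans to C2–O, C5 methyl cis to C2–O) bonded from C5 through C6(=CH2)–C15H2 to C14 of ring C; ring C has C9 (CH3, allyl), C10–OSiEt3 cis to allyl, C13 (CH3, OH cis to the C9 methyl), C14 (OH trans to C13–OH, C15 cis to the C9 methyl) | CC1(C)[C@@H](O[Si](CC)(CC)CC)C[C@H](O[Si](C)(C)C(C)(C)C)[C@]1(C)C(=C)C[C@]1(O)[C@](C)(O)CC[C@@H](O[Si](CC)(CC)CC)[C@@]1(C)CC=C | intermediate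
25 | tetraol: 24 with both triethylsilyl groups removed (free C2, C10, C13, C14 hydroxyls) | CC1(C)[C@@H](O)C[C@H](O[Si](C)(C)C(C)(C)C)[C@]1(C)C(=C)C[C@]1(O)[C@](C)(O)CC[C@@H](O)[C@@]1(C)CC=C | intermediate
26 | dibromide: 25 with C2–OH and C10–OH replaced by bromine with inversion (C2–Br cis to C4–O, C10–Br cis to the C9 methyl) | CC1(C)[C@H](Br)C[C@H](O[Si](C)(C)C(C)(C)C)[C@]1(C)C(=C)C[C@]1(O)[C@](C)(O)CC[C@H](Br)[C@@]1(C)CC=C | intermediate
27 | bis-ozonide of 26 (a 1,2,4-trioxolane at C6 and at C7) | CC1(C)[C@H](Br)C[C@H](O[Si](C)(C)C(C)(C)C)[C@]1(C)C3(OCOO3)C[C@]1(O)[C@](C)(O)CC[C@H](Br)[C@@]1(C)CC3OCOO3 | intermediate (not isolated)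
28 | keto aldehyde: C6 ketone and C7 aldehyde (largely the lactol with C14–OH) | CC1(C)[C@H](Br)C[C@H](O[Si](C)(C)C(C)(C)C)[C@]1(C)C(=O)C[C@]1(O)[C@](C)(O)CC[C@H](Br)[C@@]1(C)CC=O | intermediate
29 | keto triol: 28 with the aldehyde reduced to the C7 primary alcohol | CC1(C)[C@H](Br)C[C@H](O[Si](C)(C)C(C)(C)C)[C@]1(C)C(=O)C[C@]1(O)[C@](C)(O)CC[C@H](Br)[C@@]1(C)CCO | intermediate
30 | iodo ketone: β-hydroxy ketone with the 2-iodoethyl arm on C9 (precursor of the key step) | CC1(C)[C@H](Br)C[C@H](O[Si](C)(C)C(C)(C)C)[C@]1(C)C(=O)C[C@]1(O)[C@](C)(O)CC[C@H](Br)[C@@]1(C)CCI | intermediate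
31 | neoirietetraol 4-(tert-butyldimethylsilyl) ether | CC1(C)[C@H](Br)C[C@H](O[Si](C)(C)C(C)(C)C)[C@]1(C)[C@@]1(O)CC[C@]2(C)[C@@H](Br)CC[C@@](C)(O)[C@@]2(O)C1 | intermediate
32 | neoirietetraol | CC1(C)[C@H](Br)C[C@H](O)[C@]1(C)[C@@]1(O)CC[C@]2(C)[C@@H](Br)CC[C@@](C)(O)[C@@]2(O)C1 | target

Total steps: 23. Longest linear sequence: 18 steps (steps 1–10, then 16–23).

Steps most likely to fail

Step 16. The fully substituted C14 carbonyl may add the allylsilane too slowly, or facial control may be lost if the titanium chelate does not hold.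

Step 22. The alkylsamarium may be protonated by the two free hydroxyls (simple deiodination), the β-oxido ketone may fragment by retro-aldol, or electron transfer to the C–Br bonds may compete. The fallback sets out from 26 and forms the C6–C7 bond by ring-closing metathesis of the allyl arm onto the 1,1-disubstituted alkene (second-generation Hoveyda–Grubbs catalyst, toluene, 80 °C), giving the ring B cyclohexene F2. Mukaiyama hydration (Mn(dpm)3, PhSiH3, O2, i-PrOH) should then place the hydroxyl on the tertiary C6 with the bulky ring A group equatorial, and the route is rejoined at 31.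

Step 18. Elimination or a 1,2-shift at the two neopentylic centres may outrun substitution at the temperature the phosphonium route needs, and traces of acid may etherify the homoallylic diol. The fallback sets out from 25 and separates activation from displacement. Both secondary carbinols are converted at −40 °C (Tf2O, pyridine, CH2Cl2; tertiary hydroxyls untouched) into the bis-triflate F1, which is displaced with Bu4NBr in toluene at 0 °C → rt, again with inversion, to rejoin the route at 26.

Further compounds
F1 | step 18 | 2,10-bis(trifluoromethanesulfonate) of 25 | CC1(C)[C@@H](OS(=O)(=O)C(F)(F)F)C[C@H](O[Si](C)(C)C(C)(C)C)[C@]1(C)C(=C)C[C@]1(O)[C@](C)(O)CC[C@@H](OS(=O)(=O)C(F)(F)F)[C@@]1(C)CC=C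
F2 | step 22 | 6,7-alkene corresponding to 31 (ring B cyclohexene C6=C7, no C6 hydroxyl) | CC1(C)[C@H](Br)C[C@H](O[Si](C)(C)C(C)(C)C)[C@]1(C)C1=CC[C@]2(C)[C@@H](Br)CC[C@@](C)(O)[C@@]2(O)C1
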